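**Retrosynthetic overview** (germacrane numbering: C1 ketone, C2–C3 methylenes, C4(Me)=C5 Z-alkene, C6 lactone carbinol, C7 ring-fusion CH, C8 isovalerate carbinol, C9 methylene, C10 tertiary carbinol, C11(=C13H2)–C12 lactone carbons)

1. The α-methylene-γ-lactone (O6–C12) is made last, by oxidative lactonisation of a 2-methylene-1,4-diol (C6–OH and C12–OH); C12 is carried as a PMB ether.
2. The cyclodecene ring is opened at C1–C2: two electrophilic carbons (acyl C1 and iodide-bearing C2) are joined reductively with SmI2, run as a ring expansion of a seven-membered lactone (ring O6–C1–C10–C9–C8–C7–C6).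
3. The enabling feature is that O6 is tied to C2 by the short bridge C3–C4=C5–C6, which the Z-alkene holds folded, and that C1 is an α-oxygenated acyl carbon. C1 can therefore be parked as an ester on O6, so the ten-ring closure becomes a seven-membered addition followed by C1–O6 scission, which also returns the free O6–H needed for the last lactone.
4. The ε-lactone comes from a seco acid. C6 and the O8 isovalerate are set together by an Evans–Tishchenko reduction, and C7/C8 by a boron anti-aldol between a Z-enone (C2–C7, C11–C13, from a six-membered unsaturated lactone) and an aldehyde (C8–C10, C1) from (R)-citramalic acid, which supplies C10.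
5. Order of ring formation: dioxolanone (protecting ring) → ε-lactone (temporary ring) → cyclodecenone (key step) → α-methylene-γ-butyrolactone.

Key step: step 14

Assumption: lactone 8 is taken as purchasable, and the bis(menthylmethyl)boron bromide is defined as the enantiomer whose enol borinate gives the 8R aldol with 4.

**Step 1**
Reactants: 1 (R)-citramalic acid
Product: 2 2-[(4R)-2,2,4-trimethyl-5-oxo-1,3-dioxolan-4-yl]acetic acid
Conditions: 2,2-dimethoxypropane, TsOH·H2O (cat.), rt
Reagents that add atoms: 2,2-dimethoxypropane, COC(C)(C)OC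
Why: Acid-catalysed transketalisation should close the five-membered 1,3-dioxolan-4-one on the α-hydroxy acid rather than a six-membered ring, masking C1 and O10 together and leaving the C8 carboxyl free, with the chiral-pool centre C10 untouched.

**Step 2**
Reactants: 2 2-[(4R)-2,2,4-trimethyl-5-oxo-1,3-dioxolan-4-yl]acetic acid
Product: 3 (5R)-5-(2-hydroxyethyl)-2,2,5-trimethyl-1,3-dioxolan-4-one
Conditions: BH3·SMe2, THF, 0 °C to rt; MeOH quench
Reagents that add atoms: none
Why: Borane reduction of a free carboxylic acid (through the acyloxyborane) is much faster than attack on the ester-type dioxolanone carbonyl, so the primary alcohol should form chemoselectively.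

**Step 3**
Reactants: 3 (5R)-5-(2-hydroxyethyl)-2,2,5-trimethyl-1,3-dioxolan-4-one
Product: 4 2-[(4R)-2,2,4-trimethyl-5-oxo-1,3-dioxolan-4-yl]acetaldehyde
Conditions: TEMPO (cat.), PhI(OAc)2, CH2Cl2, rt
Reagents that add atoms: none
Why: Oxoammonium (TEMPO) oxidation stops at the aldehyde under nearly neutral conditions that should neither open the dioxolanone nor cause β-elimination.

**Step 4**
Reactants: 5 (4-methoxyphenyl)methanol; 6 3-chloro-2-(chloromethyl)prop-1-ene
Product: 7 1-({[2-(chloromethyl)prop-2-en-1-yl]oxy}methyl)-4-methoxybenzene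
Conditions: NaH, Bu4NI (cat.), THF, 0 °C to rt, the dichloride in threefold excess
Reagents that add atoms: none
Why: Williamson etherification at an allylic primary chloride, with the symmetrical dichloride in excess to hold the reaction at mono-substitution.

**Step 5**
Reactants: 8 4-methyl-5,6-dihydro-2H-pyran-2-one; 9 N,O-dimethylhydroxylamine hydrochloride
Product: 10 (2Z)-5-hydroxy-N-methoxy-N,3-dimethylpent-2-enamide
Conditions: AlMe3, CH2Cl2, 0 °C to rt; aq. potassium sodium tartrate
Reagents that add atoms: none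
Why: Aminolysis of the lactone by the aluminium amide formed in the flask (Weinreb amide synthesis) opens the ring without touching the alkene, so the ring-enforced Z geometry of C4=C5 is carried into the open chain.

**Step 6**
Reactants: 10 (2Z)-5-hydroxy-N-methoxy-N,3-dimethylpent-2-enamide
Product: 11 (2Z)-5-chloro-N-methoxy-N,3-dimethylpent-2-enamide
Conditions: PPh3, N-chlorosuccinimide, CH2Cl2, 0 °C
Reagents that add atoms: N-chlorosuccinimide, O=C1CCC(=O)N1Cl
Why: Appel-type chlorination (phosphonium activation, then SN2 by chloride) of the primary alcohol, run at once so that the Z-hydroxy amide cannot relactonise.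

**Step 7**
Reactants: 7 1-({[2-(chloromethyl)prop-2-en-1-yl]oxy}methyl)-4-methoxybenzene; 11 (2Z)-5-chloro-N-methoxy-N,3-dimethylpent-2-enamide
Product: 13 (5Z)-8-chloro-2-{[(4-methoxybenzyl)oxy]methyl}-6-methylocta-1,5-dien-4-one, via allylmagnesium chloride 12 (not isolated)
Conditions: Mg turnings, THF, 0 °C (slow addition of 7); then 11, −78 to −30 °C; cold aq. NH4Cl
Reagents that add atoms: none
Why: Weinreb ketone synthesis, in which the allyl Grignard reagent adds 1,2 and the chelated tetrahedral adduct survives until the cold buffered quench, which should prevent over-addition and keep the new β,γ-alkene out of conjugation.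

**Step 8**
Reactants: 13 (5Z)-8-chloro-2-{[(4-methoxybenzyl)oxy]methyl}-6-methylocta-1,5-dien-4-one; 4 2-[(4R)-2,2,4-trimethyl-5-oxo-1,3-dioxolan-4-yl]acetaldehyde
Product: 15 (5R)-5-[(2R,3R,5Z)-8-chloro-2-hydroxy-3-{3-[(4-methoxybenzyl)oxy]prop-1-en-2-yl}-6-methyl-4-oxooct-5-en-1-yl]-2,2,5-trimethyl-1,3-dioxolan-4-one, via enol borinate 14 (not isolated)
Conditions: bis(menthylmethyl)boron bromide (the antipode giving 15), Et3N, Et2O, −78 to 0 °C; then 4, −78 °C; MeOH/pH 7 buffer
Reagents that add atoms: none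
Why: Boron-mediated anti-aldol reaction, in which the doubly activated C7 methylene is enolised to the (E)-enol borinate 14 and this adds to 4 through a closed chair (Zimmerman–Traxler) transition state to give the 7,8-anti adduct, the C2-symmetric chiral ligands on boron choosing the aldehyde face that sets 8R and hence 7R (reagent control), while the dioxolanone is inert to boron enolates.

**Step 9**
Reactants: 15 (the anti-aldol adduct); 16 3-methylbutanal
Product: 18 (2R,3S,4R,5Z)-8-chloro-4-hydroxy-3-{3-[(4-methoxybenzyl)oxy]prop-1-en-2-yl}-6-methyl-1-[(4R)-2,2,4-trimethyl-5-oxo-1,3-dioxolan-4-yl]oct-5-en-2-yl 3-methylbutanoate, via hemiacetal 17 (not isolated)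
Conditions: SmI2 (0.3 equiv) premixed with a sixfold excess of the aldehyde, THF, −10 °C; then the aldol adduct; aq. NaHCO3
Reagents that add atoms: none
Why: Evans–Tishchenko reduction, in which the trivalent samarium pinacolate that SmI2 forms with part of the excess aldehyde binds hemiacetal 17 of the C8 hydroxyl, and 17 delivers its hydride intramolecularly to the C6 ketone through a chair-like six-membered transition state with the C7 and C8 substituents equatorial, so that C6 is set anti to O8 (6R) and the oxidised aldehyde remains as the C8 isovalerate.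

**Step 10**
Reactants: 18 (the hydroxy ester)
Product: 19 (2R,4R,5S,6R,7Z)-10-chloro-2,6-dihydroxy-5-{3-[(4-methoxybenzyl)oxy]prop-1-en-2-yl}-2,8-dimethyl-4-[(3-methylbutanoyl)oxy]dec-7-enoic acid
Conditions: AcOH/H2O/THF (3:1:1), 45 °C
Reagents that add atoms: none
Why: Mild aqueous acid should cleave the ketal C–O bonds of the dioxolanone (acetal hydrolysis with loss of acetone) much faster than it touches the isovalerate or the PMB ether, unveiling the tertiary α-hydroxy acid.

**Step 11**
Reactants: 19 (the seco acid)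
Product: 21 (3R,5R,6R,7R)-7-[(1Z)-4-chloro-2-methylbut-1-en-1-yl]-3-hydroxy-6-{3-[(4-methoxybenzyl)oxy]prop-1-en-2-yl}-3-methyl-2-oxooxepan-5-yl 3-methylbutanoate, via mixed anhydride 20 (not isolated)
Conditions: 2-methyl-6-nitrobenzoic anhydride, Et3N, DMAP (cat.), CH2Cl2, rt, slow addition (2 mM)
Reagents that add atoms: none
Why: Shiina lactonisation, in which carboxyl activation makes C1 far more electrophilic than the isovalerate carbonyl, so the only available secondary hydroxyl (O6) should close the seven-membered lactone (7-exo-trig) before any acyl migration, the tertiary C10 hydroxyl being unable to compete.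

**Step 12**
Reactants: 21 (the chloro lactone)
Product: 22 (3R,5R,6R,7R)-3-hydroxy-7-[(1Z)-4-iodo-2-methylbut-1-en-1-yl]-6-{3-[(4-methoxybenzyl)oxy]prop-1-en-2-yl}-3-methyl-2-oxooxepan-5-yl 3-methylbutanoate
Conditions: NaI, acetone, reflux, dark
Reagents that add atoms: sodium iodide, [Na+].[I-]
Why: Finkelstein exchange (SN2, driven by precipitation of NaCl) turns the primary chloride into the iodide needed for single-electron reduction.

**Step 13**
Reactants: 22 (the iodo lactone)
Product: 23 (3R,5R,6R,7R)-7-[(1Z)-4-iodo-2-methylbut-1-en-1-yl]-6-{3-[(4-methoxybenzyl)oxy]prop-1-en-2-yl}-3-methyl-2-oxo-3-[(trimethylsilyl)oxy]oxepan-5-yl 3-methylbutanoate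
Conditions: 1-(trimethylsilyl)imidazole, CH2Cl2, rt
Reagents that add atoms: 1-(trimethylsilyl)imidazole, C[Si](C)(C)n1ccnc1
Why: Silylation by a strong silyl donor caps the tertiary C10 hydroxyl, the only acidic proton that could quench an organosamarium.

**Step 14**
Reactants: 23 (the silylated iodo lactone)
Product: 27 (1R,3R,7Z,9R,10S)-3,9-dihydroxy-10-{3-[(4-methoxybenzyl)oxy]prop-1-en-2-yl}-3,7-dimethyl-4-oxocyclodec-7-en-1-yl 3-methylbutanoate, via alkylsamarium 24 (not isolated), via bridged samarium hemiketal 25 (not isolated), via silyl ether 26 (not isolated)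
Conditions: SmI2 (2.2 equiv), tris(dibenzoylmethanato)iron (2 mol %), THF, −30 to 0 °C, slow addition of the iodo lactone over 1 h; then 0.5 M aq. HCl, 0 °C
Reagents that add atoms: none
Why: Divalent samarium (iron-catalysed) reduces the C2–I bond by two single-electron transfers to the alkylsamarium 24, which adds to the lactone carbonyl C1 through a seven-membered array (C2–C3–C4=C5–C6–O6–C1, folded by the Z-alkene) to give the bridged hemiketal alkoxide 25, whose C1–O6 bond then breaks to leave the C1 ketone and free O6–H. This is a Barbier-type intramolecular nucleophilic acyl substitution with ring expansion, and the closest known reaction type is the SmI2-promoted ring expansion of ω-iodoalkyl lactones to hydroxycycloalkanones. The ten-membered carbocycle is therefore closed not by a direct ten-ring closure but by a 7-exo-trig addition followed by C–O fragmentation of the 11-oxabicyclo[4.4.1]undecene intermediate, a three-atom ring expansion. No new stereocentre is formed (C1 ends sp2), C6, C7, C8 and C10 are not touched, and the Z geometry of C4=C5 should survive because no allylic intermediate is involved. The step needs chemoselectivity between two ester carbonyls, and proximity secures it: the lactone carbonyl is the acyl group carried by O6, which the four-carbon bridge C3–C6 ties to C2, whereas the isovalerate carbonyl could only be reached through a nine-membered array. Over-addition and reductive loss of the α-oxygen should be held back because the ketone stays masked as the trivalent-samarium hemiketal 25 until the quench, and the acidic work-up also removes the silyl group from 26.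

**Step 15**
Reactants: 27 (the cyclodecenone diol)
Product: 28 (1R,3R,7Z,9R,10S)-3,9-dihydroxy-10-(3-hydroxyprop-1-en-2-yl)-3,7-dimethyl-4-oxocyclodec-7-en-1-yl 3-methylbutanoate
Conditions: DDQ, CH2Cl2/pH 7 buffer, 0 °C
Reagents that add atoms: none
Why: Oxidative PMB cleavage by DDQ (hydride abstraction at the electron-rich benzylic position, then hydrolysis of the oxocarbenium ion) should free the primary allylic alcohol without affecting the ester, ketone or alkenes.

**Step 16**
Reactants: 28 (the triol)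
Product: 31 CNP0105188.1, via enal 29 (not isolated), via lactol 30 (not isolated)
Conditions: TEMPO (cat.), PhI(OAc)2 (2.5 equiv), CH2Cl2, rt
Reagents that add atoms: none
Why: TEMPO/PhI(OAc)2 oxidative lactonisation, in which the primary allylic alcohol is oxidised first to enal 29, this is trapped by the neighbouring C6 hydroxyl as the five-membered lactol 30, and 30 is oxidised on to the α-methylene-γ-butyrolactone, the trans ring fusion being fixed by the existing C6 and C7 centres.

**Compound list**

1 | (R)-citramalic acid, (2R)-2-hydroxy-2-methylbutanedioic acid | OC(=O)[C@](C)(O)CC(=O)O | starting material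
2 | 2-[(4R)-2,2,4-trimethyl-5-oxo-1,3-dioxolan-4-yl]acetic acid | O=C1OC(C)(C)O[C@]1(C)CC(=O)O | intermediate
3 | (5R)-5-(2-hydroxyethyl)-2,2,5-trimethyl-1,3-dioxolan-4-one | O=C1OC(C)(C)O[C@]1(C)CCO | intermediate
4 | 2-[(4R)-2,2,4-trimethyl-5-oxo-1,3-dioxolan-4-yl]acetaldehyde | O=C1OC(C)(C)O[C@]1(C)CC=O | intermediate
5 | (4-methoxyphenyl)methanol | COc1ccc(CO)cc1 | starting material
6 | 3-chloro-2-(chloromethyl)prop-1-ene | C=C(CCl)CCl | starting material
7 | 1-({[2-(chloromethyl)prop-2-en-1-yl]oxy}methyl)-4-methoxybenzene | COc1ccc(COCC(=C)CCl)cc1 | intermediate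
8 | 4-methyl-5,6-dihydro-2H-pyran-2-one | CC1=CC(=O)OCC1 | starting material
9 | N,O-dimethylhydroxylamine hydrochloride | CNOC.Cl | starting material
10 | (2Z)-5-hydroxy-N-methoxy-N,3-dimethylpent-2-enamide | CON(C)C(=O)/C=C(/C)CCO | intermediate
11 | (2Z)-5-chloro-N-methoxy-N,3-dimethylpent-2-enamide | CON(C)C(=O)/C=C(/C)CCCl | intermediate
12 | chloro(2-{[(4-methoxybenzyl)oxy]methyl}prop-2-en-1-yl)magnesium | COc1ccc(COCC(=C)C[Mg]Cl)cc1 | intermediate (not isolated)
13 | (5Z)-8-chloro-2-{[(4-methoxybenzyl)oxy]methyl}-6-methylocta-1,5-dien-4-one | COc1ccc(COCC(=C)CC(=O)/C=C(/C)CCCl)cc1 | intermediate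
14 | {[(3E,5Z)-8-chloro-2-{[(4-methoxybenzyl)oxy]methyl}-6-methylocta-1,3,5-trien-4-yl]oxy}bis(menthylmethyl)borane (one enantiomer; menthyl stereocentres left unspecified in the SMILES) | COc1ccc(COCC(=C)/C=C(/OB(CC2CC(C)CCC2C(C)C)CC2CC(C)CCC2C(C)C)\C=C(\C)CCCl)cc1 | intermediate (not isolated)
15 | (5R)-5-[(2R,3R,5Z)-8-chloro-2-hydroxy-3-{3-[(4-methoxybenzyl)oxy]prop-1-en-2-yl}-6-methyl-4-oxooct-5-en-1-yl]-2,2,5-trimethyl-1,3-dioxolan-4-one | O=C1OC(C)(C)O[C@]1(C)C[C@@H](O)[C@@H](C(=C)COCc2ccc(OC)cc2)C(=O)/C=C(/C)CCCl | intermediate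
16 | 3-methylbutanal | CC(C)CC=O | starting material
17 | hemiacetal of 15 (at O8) with 3-methylbutanal, hemiacetal carbon undefined | O=C1OC(C)(C)O[C@]1(C)C[C@@H](OC(O)CC(C)C)[C@@H](C(=C)COCc2ccc(OC)cc2)C(=O)/C=C(/C)CCCl | intermediate (not isolated)
18 | (2R,3S,4R,5Z)-8-chloro-4-hydroxy-3-{3-[(4-methoxybenzyl)oxy]prop-1-en-2-yl}-6-methyl-1-[(4R)-2,2,4-trimethyl-5-oxo-1,3-dioxolan-4-yl]oct-5-en-2-yl 3-methylbutanoate | O=C1OC(C)(C)O[C@]1(C)C[C@@H](OC(=O)CC(C)C)[C@@H](C(=C)COCc2ccc(OC)cc2)[C@H](O)/C=C(/C)CCCl | intermediate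
19 | (2R,4R,5S,6R,7Z)-10-chloro-2,6-dihydroxy-5-{3-[(4-methoxybenzyl)oxy]prop-1-en-2-yl}-2,8-dimethyl-4-[(3-methylbutanoyl)oxy]dec-7-enoic acid | OC(=O)[C@](C)(O)C[C@@H](OC(=O)CC(C)C)[C@@H](C(=C)COCc1ccc(OC)cc1)[C@H](O)/C=C(/C)CCCl | intermediate
20 | mixed anhydride of 19 with 2-methyl-6-nitrobenzoic acid | Cc1cccc([N+](=O)[O-])c1C(=O)OC(=O)[C@](C)(O)C[C@@H](OC(=O)CC(C)C)[C@@H](C(=C)COCc1ccc(OC)cc1)[C@H](O)/C=C(/C)CCCl | intermediate (not isolated)
21 | (3R,5R,6R,7R)-7-[(1Z)-4-chloro-2-methylbut-1-en-1-yl]-3-hydroxy-6-{3-[(4-methoxybenzyl)oxy]prop-1-en-2-yl}-3-methyl-2-oxooxepan-5-yl 3-methylbutanoate | O=C1O[C@H](/C=C(/C)CCCl)[C@H](C(=C)COCc2ccc(OC)cc2)[C@H](OC(=O)CC(C)C)C[C@@]1(C)O | intermediate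
22 | (3R,5R,6R,7R)-3-hydroxy-7-[(1Z)-4-iodo-2-methylbut-1-en-1-yl]-6-{3-[(4-methoxybenzyl)oxy]prop-1-en-2-yl}-3-methyl-2-oxooxepan-5-yl 3-methylbutanoate | O=C1O[C@H](/C=C(/C)CCI)[C@H](C(=C)COCc2ccc(OC)cc2)[C@H](OC(=O)CC(C)C)C[C@@]1(C)O | intermediate
23 | (3R,5R,6R,7R)-7-[(1Z)-4-iodo-2-methylbut-1-en-1-yl]-6-{3-[(4-methoxybenzyl)oxy]prop-1-en-2-yl}-3-methyl-2-oxo-3-[(trimethylsilyl)oxy]oxepan-5-yl 3-methylbutanoate | O=C1O[C@H](/C=C(/C)CCI)[C@H](C(=C)COCc2ccc(OC)cc2)[C@H](OC(=O)CC(C)C)C[C@@]1(C)O[Si](C)(C)C | intermediate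
24 | alkylsamarium diiodide from 23 (samarium in place of iodine at C2) | O=C1O[C@H](/C=C(/C)CC[Sm](I)I)[C@H](C(=C)COCc2ccc(OC)cc2)[C@H](OC(=O)CC(C)C)C[C@@]1(C)O[Si](C)(C)C | intermediate (not isolated)
25 | samarium alkoxide of the bridged hemiketal (11-oxabicyclo[4.4.1]undecene, C1 bonded to C2, C10, O6 and O–Sm; C1 configuration undefined) | I[Sm](I)OC12CC/C(C)=C\[C@@H](O1)[C@H](C(=C)COCc3ccc(OC)cc3)[C@H](OC(=O)CC(C)C)C[C@@]2(C)O[Si](C)(C)C | intermediate (not isolated)
26 | 3-O-trimethylsilyl ether of 27 | O[C@@H]1/C=C(/C)CCC(=O)[C@](C)(O[Si](C)(C)C)C[C@@H](OC(=O)CC(C)C)[C@H]1C(=C)COCc2ccc(OC)cc2 | intermediate (not isolated)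
27 | (1R,3R,7Z,9R,10S)-3,9-dihydroxy-10-{3-[(4-methoxybenzyl)oxy]prop-1-en-2-yl}-3,7-dimethyl-4-oxocyclodec-7-en-1-yl 3-methylbutanoate | O[C@@H]1/C=C(/C)CCC(=O)[C@](C)(O)C[C@@H](OC(=O)CC(C)C)[C@H]1C(=C)COCc2ccc(OC)cc2 | intermediate
28 | (1R,3R,7Z,9R,10S)-3,9-dihydroxy-10-(3-hydroxyprop-1-en-2-yl)-3,7-dimethyl-4-oxocyclodec-7-en-1-yl 3-methylbutanoate | O[C@@H]1/C=C(/C)CCC(=O)[C@](C)(O)C[C@@H](OC(=O)CC(C)C)[C@H]1C(=C)CO | intermediate
29 | enal from 28 (C12 aldehyde, C6 hydroxyl free) | O[C@@H]1/C=C(/C)CCC(=O)[C@](C)(O)C[C@@H](OC(=O)CC(C)C)[C@H]1C(=C)C=O | intermediate (not isolated)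
30 | lactol from 29 (O6–C12 hemiacetal, C12 configuration undefined) | C=C1C(O)O[C@@H]2/C=C(/C)CCC(=O)[C@](C)(O)C[C@@H](OC(=O)CC(C)C)[C@@H]12 | intermediate (not isolated)
31 | CNP0105188.1, (3aR,4R,6R,10Z,11aR)-6-hydroxy-6,10-dimethyl-3-methylidene-2,7-dioxo-2,3,3a,4,5,6,7,8,9,11a-decahydrocyclodeca[b]furan-4-yl 3-methylbutanoate | C=C1C(=O)O[C@@H]2/C=C(/C)CCC(=O)[C@](C)(O)C[C@@H](OC(=O)CC(C)C)[C@@H]12 | target

**Step count and risks**

Total step count: 16. Longest linear sequence: 12 steps (steps 5 to 16, from lactone 8; the branch from 1 through steps 1–3 and 8–16 is equally long).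

The three steps most likely to fail:

1. Step 14 (key step). The alkylsamarium may be protonated or reduced on before it reaches C1 (net loss of iodine without ring closure), or the ketone, once unmasked in the flask, may take up further electrons and lose the C10 oxygen. The fallback gives up the lactone relay and closes the same C1–C2 bond by a nickel-catalysed reductive ketone synthesis on an open-chain thioester. It sets out from seco acid 19. Silylation of the C6 hydroxyl (TESCl, imidazole, DMF; the silyl ester is hydrolysed on aqueous work-up) should give the 6-O-triethylsilyl acid F1. Halide exchange (NaI, acetone) gives the iodo acid F2, and 2,2′-dipyridyl disulfide/PPh3 turns this into the S-2-pyridyl thioester F3. NiBr2(4,4′-di-tert-butyl-2,2′-bipyridine), zirconocene dichloride (C5H5)2ZrCl2 and Zn dust in 1,3-dimethyl-2-imidazolidinone/ethyl acetate at high dilution should couple the alkyl iodide with the thioester carbonyl to give the ten-membered ketone F4. HF·pyridine then removes the silyl group, and the fallback comes back to the route at 27.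

2. Step 8. The boron ligands may discriminate poorly between the two faces of aldehyde 4 (the resident C10 centre is remote and may be mismatched), or the anti selectivity may be eroded by γ-attack or double-bond migration of the dienolate. The fallback drops reagent control and sets out from 13 and 4. The (E)-enol borinate of 13 is generated with achiral dicyclohexylboron chloride/Et3N (Et2O, −78 to 0 °C), which secures only the 7,8-anti relation, and 4 is added. Because the C10 centre is fixed, the two anti adducts are diastereomers, so 15 is separated by chromatography from the (7S,8S) isomer F5. F5 is cleaved back to 13 and 4 by base-mediated retro-aldol reaction and recycled, and the fallback comes back to the route at 15.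

3. Step 9. Before hydride transfer the free C8 hydroxyl may attack the dioxolanone carbonyl (five-membered lactone with loss of acetone), or the isovalerate may migrate to O6 after the reduction. The fallback separates acylation from reduction and sets out from 15. The C8 hydroxyl is first acylated with 3-methylbutanoic anhydride under Sc(OSO2CF3)3 catalysis (MeCN, −20 °C, no base, so no β-elimination) to give the keto ester F6. The Z-enone carbonyl is then reduced 1,2 with catecholborane and the enantiomer of 2-methyl-CBS-oxazaborolidine that delivers 6R (Corey–Bakshi–Shibata reduction, catalyst control), and the fallback comes back to the route at 18.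

**Further compounds**

F1 | step 14 | (2R,4R,5R,6R,7Z)-10-chloro-2-hydroxy-5-{3-[(4-methoxybenzyl)oxy]prop-1-en-2-yl}-2,8-dimethyl-4-[(3-methylbutanoyl)oxy]-6-[(triethylsilyl)oxy]dec-7-enoic acid | OC(=O)[C@](C)(O)C[C@@H](OC(=O)CC(C)C)[C@@H](C(=C)COCc1ccc(OC)cc1)[C@H](O[Si](CC)(CC)CC)/C=C(/C)CCCl
F2 | step 14 | (2R,4R,5R,6R,7Z)-2-hydroxy-10-iodo-5-{3-[(4-methoxybenzyl)oxy]prop-1-en-2-yl}-2,8-dimethyl-4-[(3-methylbutanoyl)oxy]-6-[(triethylsilyl)oxy]dec-7-enoic acid | OC(=O)[C@](C)(O)C[C@@H](OC(=O)CC(C)C)[C@@H](C(=C)COCc1ccc(OC)cc1)[C@H](O[Si](CC)(CC)CC)/C=C(/C)CCI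
F3 | step 14 | S-(pyridin-2-yl) (2R,4R,5R,6R,7Z)-2-hydroxy-10-iodo-5-{3-[(4-methoxybenzyl)oxy]prop-1-en-2-yl}-2,8-dimethyl-4-[(3-methylbutanoyl)oxy]-6-[(triethylsilyl)oxy]dec-7-enethioate | O=C(Sc1ccccn1)[C@](C)(O)C[C@@H](OC(=O)CC(C)C)[C@@H](C(=C)COCc1ccc(OC)cc1)[C@H](O[Si](CC)(CC)CC)/C=C(/C)CCI
F4 | step 14 | (1R,3R,7Z,9R,10R)-3-hydroxy-10-{3-[(4-methoxybenzyl)oxy]prop-1-en-2-yl}-3,7-dimethyl-4-oxo-9-[(triethylsilyl)oxy]cyclodec-7-en-1-yl 3-methylbutanoate | CC[Si](CC)(CC)O[C@@H]1/C=C(/C)CCC(=O)[C@](C)(O)C[C@@H](OC(=O)CC(C)C)[C@H]1C(=C)COCc2ccc(OC)cc2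
F5 | step 8 | (5R)-5-[(2S,3S,5Z)-8-chloro-2-hydroxy-3-{3-[(4-methoxybenzyl)oxy]prop-1-en-2-yl}-6-methyl-4-oxooct-5-en-1-yl]-2,2,5-trimethyl-1,3-dioxolan-4-one | O=C1OC(C)(C)O[C@]1(C)C[C@H](O)[C@H](C(=C)COCc2ccc(OC)cc2)C(=O)/C=C(/C)CCCl
F6 | step 9 | (2R,3R,5Z)-8-chloro-3-{3-[(4-methoxybenzyl)oxy]prop-1-en-2-yl}-6-methyl-4-oxo-1-[(4R)-2,2,4-trimethyl-5-oxo-1,3-dioxolan-4-yl]oct-5-en-2-yl 3-methylbutanoate | O=C1OC(C)(C)O[C@]1(C)C[C@@H](OC(=O)CC(C)C)[C@@H](C(=C)COCc2ccc(OC)cc2)C(=O)/C=C(/C)CCCl
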